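**Retrosynthetic overview**
1. Target 22 ⇒ open-chain enal–allylboronate 20 by cutting C6–C7 and the lactone C–O. The ten-membered ring closes first (C6–C7, the bond made from farnesyl C1 to C10 in germacrene biosynthesis); the γ-lactone closes second (O6 onto C12) in the same flask.
2. 20 ⇒ vinyl iodide 19 (CO becomes C6) ⇒ terminal alkene 16 + boryl acrylate 18 (cross-metathesis, C7=C11).
3. 16 ⇒ (Z)-enal 12 + allylboronate 13 (catalytic asymmetric allylboration sets C9).
4. 12 ⇒ phosphonium salt 8 + 1,1-dimethoxyacetone 9 (Z-selective Wittig, C1=C10).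
5. 8 ⇒ propargyl alcohol 1 + Grignard reagent from 2 (anti-carbomagnesiation/iodination fixes the C4=C5 geometry).

Assumption: germacrane numbering is used (lactone carbons C6/C7, acetoxy carbon C9, acyloxymethyl C15), the target SMILES is read as 6R,7R,9S with a cis-fused lactone, a ring-cis C1=C10 and a ring-trans C4=C5 alkene, and (R)-TRIP is taken to deliver allyl groups to the aldehyde Re face, so (S)-TRIP is used for Si-face attack.

**Route**

Step 1
Reactants: 1 prop-2-yn-1-ol; 2 (3-bromopropoxy)(tert-butyl)dimethylsilane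
Product: 5 (2Z)-2-{3-[(tert-butyldimethylsilyl)oxy]propyl}-3-iodoprop-2-en-1-ol, via Grignard reagent 3 (not isolated), via magnesium chelate 4 (not isolated)
Conditions: 2, Mg, THF, rt; 1, i-PrMgCl (1.0 equiv), THF, 0 °C; then 3 (1.5 equiv), CuI (10 mol%), THF–Et2O, 0 °C→rt; I2, −40→0 °C; cold dil. HCl
Reagents that add atoms: iodine, II
Why: Copper-catalysed anti-carbomagnesiation of the magnesium propargyl alkoxide (Duboudin reaction) puts the alkyl group on the internal carbon and magnesium on the terminal carbon inside a five-membered O–Mg chelate, so iodinolysis with retention gives the (Z)-iodoalkene with iodine cis to CH2OH, which is the C6/C15 cis relationship of the target.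

Step 2
Reactants: 5 (2Z)-2-{3-[(tert-butyldimethylsilyl)oxy]propyl}-3-iodoprop-2-en-1-ol
Product: 6 (2Z)-2-{3-[(tert-butyldimethylsilyl)oxy]propyl}-3-iodoprop-2-en-1-yl 3-methylbutanoate
Conditions: 3-methylbutanoyl chloride, Et3N, DMAP (cat.), CH2Cl2, 0 °C→rt
Reagents that add atoms: 3-methylbutanoyl chloride, CC(C)CC(Cl)=O
Why: DMAP-catalysed acylation of the only free hydroxyl installs the isovalerate early and differentiates C15–O from the future C6 carbonyl, which stays masked as the vinyl iodide.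

Step 3
Reactants: 6 (2Z)-2-{3-[(tert-butyldimethylsilyl)oxy]propyl}-3-iodoprop-2-en-1-yl 3-methylbutanoate
Product: 8 {(4Z)-5-iodo-4-[(3-methylbutanoyloxy)methyl]pent-4-en-1-yl}triphenylphosphonium bromide, via alkyl bromide 7 (not isolated)
Conditions: Ph3PBr2, CH2Cl2, 0 °C→rt; then PPh3, MeCN, 80 °C
Reagents that add atoms: dibromotriphenylphosphorane, BrP(Br)(c1ccccc1)(c1ccccc1)c1ccccc1; triphenylphosphine, c1ccc(cc1)P(c1ccccc1)c1ccccc1
Why: Ph3PBr2 converts a primary TBS ether directly into the bromide through an alkoxyphosphonium ion (Appel-type substitution), and the primary bromide then quaternises PPh3 by SN2, while the vinyl iodide and the ester are inert to both reagents.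

Step 4
Reactants: 8 {(4Z)-5-iodo-4-[(3-methylbutanoyloxy)methyl]pent-4-en-1-yl}triphenylphosphonium bromide; 9 1,1-dimethoxypropan-2-one
Product: 12 (2Z)-3-iodo-2-[(3Z)-4-methyl-5-oxopent-3-en-1-yl]prop-2-en-1-yl 3-methylbutanoate, via phosphorus ylide 10 (not isolated), via dimethyl acetal 11 (not isolated)
Conditions: KHMDS, THF, −78 °C; 9, −78→0 °C; then aq. oxalic acid, THF, 0 °C
Reagents that add atoms: water, O
Why: Wittig olefination of an α-alkoxy ketone with a non-stabilised ylide under salt-free conditions (Still's Z-selective variant) places the acetal carbon cis to the chain, and brief mild-acid hydrolysis of the allylic acetal then releases the (Z)-2-methyl enal without isomerisation.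

Step 5
Reactants: 12 (2Z)-3-iodo-2-[(3Z)-4-methyl-5-oxopent-3-en-1-yl]prop-2-en-1-yl 3-methylbutanoate; 13 2-allyl-4,4,5,5-tetramethyl-1,3,2-dioxaborolane
Product: 15 (2Z)-2-[(3Z,5S)-5-hydroxy-4-methylocta-3,7-dien-1-yl]-3-iodoprop-2-en-1-yl 3-methylbutanoate, via pinacol borate 14 (not isolated)
Conditions: 13 (1.2 equiv), (S)-TRIP (5 mol%), toluene, −30 °C; aq. work-up
Reagents that add atoms: none
Why: Chiral phosphoric acid-catalysed allylboration (Antilla reaction) runs through a closed Zimmerman–Traxler chair in which (S)-TRIP directs the allyl group to the Si face of the enal, which sets C9 as S.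

Step 6
Reactants: 15 (2Z)-2-[(3Z,5S)-5-hydroxy-4-methylocta-3,7-dien-1-yl]-3-iodoprop-2-en-1-yl 3-methylbutanoate
Product: 16 (2Z)-2-[(3Z,5S)-5-acetoxy-4-methylocta-3,7-dien-1-yl]-3-iodoprop-2-en-1-yl 3-methylbutanoate
Conditions: Ac2O, Et3N, DMAP (cat.), CH2Cl2, 0 °C→rt
Reagents that add atoms: acetic anhydride, CC(=O)OC(C)=O
Why: Standard DMAP-catalysed acetylation of the secondary alcohol installs the C9 acetate without touching the stereocentre.

Step 7
Reactants: 17 methyl 2-(bromomethyl)prop-2-enoate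
Product: 18 methyl 2-[(4,4,5,5-tetramethyl-1,3,2-dioxaborolan-2-yl)methyl]prop-2-enoate
Conditions: B2pin2, CuCl (10 mol%), KOAc, DMF, rt
Reagents that add atoms: bis(pinacolato)diboron, CC1(C)OB(OC1(C)C)B1OC(C)(C)C(C)(C)O1
Why: Copper-catalysed allylic borylation with B2pin2 (Miyaura-type; SN2 and SN2′ give the same product here) delivers the bench-stable 2-alkoxycarbonyl allylboronate.

Step 8
Reactants: 16 (2Z)-2-[(3Z,5S)-5-acetoxy-4-methylocta-3,7-dien-1-yl]-3-iodoprop-2-en-1-yl 3-methylbutanoate; 18 methyl 2-[(4,4,5,5-tetramethyl-1,3,2-dioxaborolan-2-yl)methyl]prop-2-enoate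
Product: 19 methyl (2E,5S,6Z,10Z)-5-acetoxy-11-iodo-6-methyl-10-[(3-methylbutanoyloxy)methyl]-2-[(4,4,5,5-tetramethyl-1,3,2-dioxaborolan-2-yl)methyl]undeca-2,6,10-trienoate
Conditions: 18 (3 equiv), Hoveyda–Grubbs II (10 mol%), CH2Cl2, 40 °C
Reagents that add atoms: none
Why: Olefin cross-metathesis of a terminal alkene with a 1,1-disubstituted acrylate (as with methacrylates) gives the trisubstituted enoate with the chain trans to the ester and therefore cis to CH2Bpin, while the trisubstituted alkenes and the vinyl iodide do not react.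

Step 9
Reactants: 19 methyl (2E,5S,6Z,10Z)-5-acetoxy-11-iodo-6-methyl-10-[(3-methylbutanoyloxy)methyl]-2-[(4,4,5,5-tetramethyl-1,3,2-dioxaborolan-2-yl)methyl]undeca-2,6,10-trienoate
Product: 20 methyl (2E,5S,6Z,10Z)-5-acetoxy-6-methyl-10-[(3-methylbutanoyloxy)methyl]-12-oxo-2-[(4,4,5,5-tetramethyl-1,3,2-dioxaborolan-2-yl)methyl]dodeca-2,6,10-trienoate
Conditions: CO (1 atm), Pd(PPh3)4 (5 mol%), Bu3SnH (slow addition), THF, 50 °C
Reagents that add atoms: carbon monoxide, [C-]#[O+]
Why: Palladium-catalysed reductive carbonylation of the vinyl iodide (Stille formylation) gives the enal with retention of alkene geometry, because oxidative addition into C–I is much faster than ionisation of the hindered allylic esters.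

Step 10
Reactants: 20 methyl (2E,5S,6Z,10Z)-5-acetoxy-6-methyl-10-[(3-methylbutanoyloxy)methyl]-12-oxo-2-[(4,4,5,5-tetramethyl-1,3,2-dioxaborolan-2-yl)methyl]dodeca-2,6,10-trienoate
Product: 22 [(3aR,5S,6Z,10Z,11aR)-5-acetoxy-6-methyl-3-methylidene-2-oxo-2,3,3a,4,5,8,9,11a-octahydrocyclodeca[b]furan-10-yl]methyl 3-methylbutanoate, via macrocyclic borate 21 (not isolated)
Conditions: (S)-TRIP (20 mol%), 4 Å MS, toluene, 40 °C, syringe-pump addition (final 2 mM); then p-TsOH (cat.), rt
Reagents that add atoms: none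
Why: Proposed new method: a macrocyclic, chiral phosphoric acid-catalysed intramolecular allylboration in which the acid activates the pinacol boronate (P–OH···O–B and P=O···H–C(formyl) contacts) and the allyl unit adds through a closed Zimmerman–Traxler chair with C5 equatorial and C8 (cis to CH2B) axial, so that the C6–C7 bond forms with syn (6,7-cis) relative configuration by stereospecificity and with Si-face attack at C6 (6R, hence 7R) by catalyst control, after which the B–O–C6 borate acylates onto C12 to close the cis-fused α-methylene lactone; the closest known reactions are the intermolecular phosphoric acid-catalysed allylboration of aldehydes with allyl pinacolboronates and the thermal or acid-catalysed allylboration–lactonisation of 2-alkoxycarbonyl allylboronates, and the two ring alkenes preorganise the chain for ten-membered ring closure under pseudo-high dilution.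

**Compound list**
1 | prop-2-yn-1-ol | C#CCO | starting material
2 | (3-bromopropoxy)(tert-butyl)dimethylsilane | BrCCCO[Si](C)(C)C(C)(C)C | starting material
3 | {3-[(tert-butyldimethylsilyl)oxy]propyl}magnesium bromide | Br[Mg]CCCO[Si](C)(C)C(C)(C)C | intermediate
4 | cyclic (Z)-alkenylmagnesium alkoxide, 4-{3-[(tert-butyldimethylsilyl)oxy]propyl}-2,5-dihydro-1,2-oxamagnesole | [Mg]1OCC(CCCO[Si](C)(C)C(C)(C)C)=C1 | intermediate
5 | (2Z)-2-{3-[(tert-butyldimethylsilyl)oxy]propyl}-3-iodoprop-2-en-1-ol (I cis to CH2OH) | I/C=C(\CO)CCCO[Si](C)(C)C(C)(C)C | intermediate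
6 | (2Z)-2-{3-[(tert-butyldimethylsilyl)oxy]propyl}-3-iodoprop-2-en-1-yl 3-methylbutanoate | I/C=C(\COC(=O)CC(C)C)CCCO[Si](C)(C)C(C)(C)C | intermediate
7 | (2Z)-2-(3-bromopropyl)-3-iodoprop-2-en-1-yl 3-methylbutanoate | I/C=C(\COC(=O)CC(C)C)CCCBr | intermediate
8 | {(4Z)-5-iodo-4-[(3-methylbutanoyloxy)methyl]pent-4-en-1-yl}triphenylphosphonium bromide | I/C=C(\COC(=O)CC(C)C)CCC[P+](c1ccccc1)(c1ccccc1)c1ccccc1.[Br-] | intermediate
9 | 1,1-dimethoxypropan-2-one | CC(=O)C(OC)OC | starting material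
10 | {(4Z)-5-iodo-4-[(3-methylbutanoyloxy)methyl]pent-4-en-1-ylidene}triphenylphosphorane | I/C=C(\COC(=O)CC(C)C)CCC=P(c1ccccc1)(c1ccccc1)c1ccccc1 | intermediate
11 | (2Z)-2-[(3Z)-5,5-dimethoxy-4-methylpent-3-en-1-yl]-3-iodoprop-2-en-1-yl 3-methylbutanoate | I/C=C(\COC(=O)CC(C)C)CC/C=C(/C)C(OC)OC | intermediate
12 | (2Z)-3-iodo-2-[(3Z)-4-methyl-5-oxopent-3-en-1-yl]prop-2-en-1-yl 3-methylbutanoate (CHO cis to the chain) | I/C=C(\COC(=O)CC(C)C)CC/C=C(/C)C=O | intermediate
13 | 2-allyl-4,4,5,5-tetramethyl-1,3,2-dioxaborolane | C=CCB1OC(C)(C)C(C)(C)O1 | starting material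
14 | pinacol borate of 15, (2Z)-3-iodo-2-{(3Z,5S)-4-methyl-5-[(4,4,5,5-tetramethyl-1,3,2-dioxaborolan-2-yl)oxy]octa-3,7-dien-1-yl}prop-2-en-1-yl 3-methylbutanoate | I/C=C(\COC(=O)CC(C)C)CC/C=C(/C)[C@@H](OB1OC(C)(C)C(C)(C)O1)CC=C | intermediate
15 | (2Z)-2-[(3Z,5S)-5-hydroxy-4-methylocta-3,7-dien-1-yl]-3-iodoprop-2-en-1-yl 3-methylbutanoate | I/C=C(\COC(=O)CC(C)C)CC/C=C(/C)[C@@H](O)CC=C | intermediate
16 | (2Z)-2-[(3Z,5S)-5-acetoxy-4-methylocta-3,7-dien-1-yl]-3-iodoprop-2-en-1-yl 3-methylbutanoate | I/C=C(\COC(=O)CC(C)C)CC/C=C(/C)[C@@H](OC(C)=O)CC=C | intermediate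
17 | methyl 2-(bromomethyl)prop-2-enoate | C=C(CBr)C(=O)OC | starting material
18 | methyl 2-[(4,4,5,5-tetramethyl-1,3,2-dioxaborolan-2-yl)methyl]prop-2-enoate | C=C(CB1OC(C)(C)C(C)(C)O1)C(=O)OC | intermediate
19 | methyl (2E,5S,6Z,10Z)-5-acetoxy-11-iodo-6-methyl-10-[(3-methylbutanoyloxy)methyl]-2-[(4,4,5,5-tetramethyl-1,3,2-dioxaborolan-2-yl)methyl]undeca-2,6,10-trienoate | I/C=C(\COC(=O)CC(C)C)CC/C=C(/C)[C@@H](OC(C)=O)C/C=C(\CB1OC(C)(C)C(C)(C)O1)C(=O)OC | intermediate
20 | methyl (2E,5S,6Z,10Z)-5-acetoxy-6-methyl-10-[(3-methylbutanoyloxy)methyl]-12-oxo-2-[(4,4,5,5-tetramethyl-1,3,2-dioxaborolan-2-yl)methyl]dodeca-2,6,10-trienoate | O=C/C=C(\COC(=O)CC(C)C)CC/C=C(/C)[C@@H](OC(C)=O)C/C=C(\CB1OC(C)(C)C(C)(C)O1)C(=O)OC | intermediate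
21 | methyl 2-{(1R,2R,3Z,7Z,9S)-9-acetoxy-8-methyl-4-[(3-methylbutanoyloxy)methyl]-2-[(4,4,5,5-tetramethyl-1,3,2-dioxaborolan-2-yl)oxy]cyclodeca-3,7-dien-1-yl}prop-2-enoate | C=C(C(=O)OC)[C@@H]1[C@H](OB2OC(C)(C)C(C)(C)O2)/C=C(\COC(=O)CC(C)C)CC/C=C(/C)[C@@H](OC(C)=O)C1 | intermediate
22 | [(3aR,5S,6Z,10Z,11aR)-5-acetoxy-6-methyl-3-methylidene-2-oxo-2,3,3a,4,5,8,9,11a-octahydrocyclodeca[b]furan-10-yl]methyl 3-methylbutanoate (CNP0398030.1) | C=C1C(=O)O[C@@H]2/C=C(\COC(=O)CC(C)C)CC/C=C(/C)[C@@H](OC(C)=O)C[C@H]12 | target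

**Step count and risks**

Total step count: 10. Longest linear sequence: 9 steps (steps 1–6, 8, 9 and 10; step 7 is a one-step side branch).

Step 10 is the most likely to fail. The ten-membered closure with a weakly nucleophilic ester-substituted allylboronate may be too slow, may oligomerise, or the catalyst may be mismatched with the C9 stereocentre. The fallback replaces the boron chemistry with a much more reactive organoindium and sets out from 16. Palladium-catalysed formylation (CO, Bu3SnH) gives the enal (2Z)-2-[(3Z,5S)-5-acetoxy-4-methylocta-3,7-dien-1-yl]-4-oxobut-2-en-1-yl 3-methylbutanoate F1. Cross-metathesis of F1 with 17 gives the allylic bromide methyl (2Z,5S,6Z,10Z)-5-acetoxy-2-(bromomethyl)-6-methyl-10-[(3-methylbutanoyloxy)methyl]-12-oxododeca-2,6,10-trienoate F2. Indium powder in THF–water at high dilution (Barbier conditions) then generates the allylindium, which closes C6–C7 through the same chair-type syn pathway and lactonises on acidification, so the route comes back at 22. In this variant the facial selectivity rests on the C9 stereocentre alone.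

Step 8 is the second risk, because the cross-metathesis partner is a hindered 1,1-disubstituted acrylate and the E/Z ratio is not guaranteed. The fallback builds C9 and the boryl enoate in one vinylogous aldol reaction and sets out from 12. Commercial methyl 3-hydroxy-2-methylidenebutanoate is acetylated to methyl 3-acetoxy-2-methylidenebutanoate F3. Copper-catalysed SN2′ borylation with B2pin2 gives methyl (2E)-2-[(4,4,5,5-tetramethyl-1,3,2-dioxaborolan-2-yl)methyl]but-2-enoate F4. LDA and TBSCl convert F4 into the silyl dienol ether tert-butyl({1-methoxy-2-[(4,4,5,5-tetramethyl-1,3,2-dioxaborolan-2-yl)methyl]buta-1,3-dien-1-yl}oxy)dimethylsilane F5. A catalytic enantioselective vinylogous Mukaiyama aldol addition of F5 to 12 (SiCl4 with the chiral bisphosphoramide antipode that gives Si-face attack) gives methyl (2E,5S,6Z,10Z)-5-hydroxy-11-iodo-6-methyl-10-[(3-methylbutanoyloxy)methyl]-2-[(4,4,5,5-tetramethyl-1,3,2-dioxaborolan-2-yl)methyl]undeca-2,6,10-trienoate F6, and acetylation of F6 returns to the route at 19.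

Step 9 is the third risk, because palladium with tin hydride can also attack the allylic esters or reduce the product enal. The fallback avoids a hydride source and sets out from 19. Stille coupling with (tributylstannyl)methanol gives the allylic alcohol methyl (2E,5S,6Z,10Z)-5-acetoxy-12-hydroxy-6-methyl-10-[(3-methylbutanoyloxy)methyl]-2-[(4,4,5,5-tetramethyl-1,3,2-dioxaborolan-2-yl)methyl]dodeca-2,6,10-trienoate F7, which is oxidised at once with MnO2 (before any acyl migration from O15 to O6) to come back at 20.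

**Further compounds**
F1 | step 10 | (2Z)-2-[(3Z,5S)-5-acetoxy-4-methylocta-3,7-dien-1-yl]-4-oxobut-2-en-1-yl 3-methylbutanoate | O=C/C=C(\COC(=O)CC(C)C)CC/C=C(/C)[C@@H](OC(C)=O)CC=C
F2 | step 10 | methyl (2Z,5S,6Z,10Z)-5-acetoxy-2-(bromomethyl)-6-methyl-10-[(3-methylbutanoyloxy)methyl]-12-oxododeca-2,6,10-trienoate | O=C/C=C(\COC(=O)CC(C)C)CC/C=C(/C)[C@@H](OC(C)=O)C/C=C(\CBr)C(=O)OC
F3 | step 8 | methyl 3-acetoxy-2-methylidenebutanoate (racemic) | CC(OC(C)=O)C(=C)C(=O)OC
F4 | step 8 | methyl (2E)-2-[(4,4,5,5-tetramethyl-1,3,2-dioxaborolan-2-yl)methyl]but-2-enoate | C/C=C(\CB1OC(C)(C)C(C)(C)O1)C(=O)OC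
F5 | step 8 | tert-butyl({1-methoxy-2-[(4,4,5,5-tetramethyl-1,3,2-dioxaborolan-2-yl)methyl]buta-1,3-dien-1-yl}oxy)dimethylsilane | COC(O[Si](C)(C)C(C)(C)C)=C(CB1OC(C)(C)C(C)(C)O1)C=C
F6 | step 8 | methyl (2E,5S,6Z,10Z)-5-hydroxy-11-iodo-6-methyl-10-[(3-methylbutanoyloxy)methyl]-2-[(4,4,5,5-tetramethyl-1,3,2-dioxaborolan-2-yl)methyl]undeca-2,6,10-trienoate | I/C=C(\COC(=O)CC(C)C)CC/C=C(/C)[C@@H](O)C/C=C(\CB1OC(C)(C)C(C)(C)O1)C(=O)OC
F7 | step 9 | methyl (2E,5S,6Z,10Z)-5-acetoxy-12-hydroxy-6-methyl-10-[(3-methylbutanoyloxy)methyl]-2-[(4,4,5,5-tetramethyl-1,3,2-dioxaborolan-2-yl)methyl]dodeca-2,6,10-trienoate | OC/C=C(\COC(=O)CC(C)C)CC/C=C(/C)[C@@H](OC(C)=O)C/C=C(\CB1OC(C)(C)C(C)(C)O1)C(=O)OC
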